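Assumption and numbering: 3‑ethoxy‑3‑oxopropylzinc bromide (5) and ethyl 4‑(benzyloxy)acetoacetate (13) are taken as catalogue items. Terpenoid carbons are C1–C12: C3 = ring A carbonyl, C4 = CMe2–O, C5/C10 = A/B fusion, C8 bears C12, C9 bears C11. β is the face of the C10 methyl. The second six‑carbon unit is C1′ (ketone), C2′ (bears C9′), C3′ (bears C7′H2O), C4′ (bears C8′ carbonyl), C5′ and C6′ (bears C10′ methyl). Rings: A ε‑lactone, B cyclohexane, C cyclopentane, D cyclohexanone, E cyclohexane, F γ‑lactone, G the temporary cyclohexadienone.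

**Retrosynthetic overview**
1. Key disconnection: the tertiary alkyl C4–O bond of ring A. Ring A is never a carbocycle, so ring B with C5 can come from (+)‑verbenone. The C1=C2 double bond is introduced last.
2. Ring D (C11–C1′) comes from a carbonyl‑ene closure of an ene‑aldehyde. That aldehyde comes from α‑cleavage of an isotwistanone, a formal 1,2‑acyl shift that also delivers the exocyclic methylene.
3. Rings C and E come from an intramolecular Diels–Alder reaction of cyclohexadienone ring G with C8=C12. Ring F closes through its C–O bond after O‑debenzylation.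
4. Ring G comes from a Michael/aldol annulation of an isopropenyl ketone. C9–C11 and C8=C12 come from a Hosomi–Sakurai addition.
5. Order of ring formation: B (chiral pool) → A → G → C/E → F → D.

**Step 1**
Reactants: 1 (1R,5R)-(+)-verbenone
Product: 4 (S)-4-isopropenyl-3-methylcyclohex-2-enone, via tertiary iodide silyl dienol ether 2 (not isolated), via isopropenyl silyl dienol ether 3 (not isolated)
Conditions: Me3SiI, CH2Cl2, −40 °C; DBU, −40 → 0 °C; 1 M HCl
Reagents that add atoms: none
Why: Silylation of the enone oxygen triggers strain‑releasing scission of the cyclobutane bond α to the carbonyl (pinanone‑type fragmentation), E2 at a methyl group gives the isopropenyl unit, and C5 is untouched and keeps the verbenone configuration.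

**Step 2**
Reactants: 4 (S)-4-isopropenyl-3-methylcyclohex-2-enone; 5 3-ethoxy-3-oxopropylzinc bromide
Product: 6 silyl enol ether (C8–OSiMe3, Δ8(9)) carrying C10(β‑Me)(α‑CH2CH2CO2Et) and C5 β‑isopropenyl
Conditions: CuBr·SMe2 (10 mol %), Me3SiCl, DMPU, THF, −30 → 0 °C
Reagents that add atoms: chlorotrimethylsilane, C[Si](C)(C)Cl
Why: Copper‑catalysed, silyl‑accelerated homoenolate conjugate addition attacks C10 anti to the adjacent isopropenyl group, which sets the quaternary centre trans and fixes the enol ether regiospecifically towards C9.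

**Step 3**
Reactants: 6 silyl enol ether
Product: 7 alkenyl nonaflate (C8–ONf, Δ8(9))
Conditions: C4F9SO2F, Bu4NF (10 mol %), THF, 0 → 23 °C
Reagents that add atoms: perfluorobutane-1-sulfonyl fluoride, O=S(=O)(F)C(F)(F)C(F)(F)C(F)(F)C(F)(F)F
Why: Fluoride‑catalysed O‑sulfonylation of a silyl enol ether transfers the enolate regiochemistry unchanged and tolerates the ester and the isopropenyl group.

**Step 4**
Reactants: 7 alkenyl nonaflate
Product: 8 trans‑fused bicyclic ε‑lactone nonaflate (ring A closed, 5α‑H, 10β‑Me)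
Conditions: cobalt N,N'-bis(3,5-di-tert-butylsalicylidene)-1,2-cyclohexanediaminate (C36H52CoN2O2, 5 mol %), N‑fluoro‑2,4,6‑trimethylpyridinium triflate, PhSiH3, PhCF3 (0.01 M), 23 °C
Reagents that add atoms: none
Why: Proposed new method: a trivalent cobalt hydride transfers H• to the isopropenyl CH2, and the C4 radical is oxidised through an alkylcobalt species to a cation equivalent. The gauche‑held ethyl ester carbonyl captures it in a seven‑membered closure, and the liberated collidine removes the ethyl group. The closest known reaction type is hydrogen‑atom‑transfer/radical‑polar‑crossover hydroacyloxylation, which is shown for five‑ and six‑membered lactones but not for a tertiary ε‑lactone. No new stereocentre is formed, and the electron‑poor nonaflate alkene is inert.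

**Step 5**
Reactants: 8 lactone nonaflate
Product: 9 allylsilane (C8–CH2SiMe3, Δ8(9))
Conditions: Me3SiCH2MgCl, ZnCl2, THF; Pd(PPh3)4 (5 mol %), 50 °C
Reagents that add atoms: (trimethylsilyl)methylmagnesium chloride, C[Si](C)(C)C[Mg]Cl
Why: Negishi coupling of the alkenyl nonaflate installs C12, and the organozinc reagent does not attack the lactone.

**Step 6**
Reactants: 10 pentan-3-one
Product: 11 2,4-dimethylpenta-1,4-dien-3-one
Conditions: (CH2O)n, iPr2NH2·O2CCF3, CF3CO2H (cat.), THF, reflux
Reagents that add atoms: formaldehyde, C=O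
Why: Double Mannich‑type α‑methylenation of a symmetrical ketone.

**Step 7**
Reactants: 9 allylsilane; 11 2,4-dimethylpenta-1,4-dien-3-one
Product: 12 isopropenyl ketone (C9 α‑CH2CH(CH3)C(=O)C(CH3)=CH2, 9β‑H, C8=C12 exocyclic; epimers at C2′)
Conditions: TiCl4, 2,6‑di‑tert‑butylpyridine, CH2Cl2, −78 °C
Reagents that add atoms: none
Why: In this Hosomi–Sakurai conjugate addition C9 attacks the unhindered CH2 terminus from the α face, anti to the axial C10 methyl, which sets 9β‑H; loss of silicon then creates the exocyclic methylene.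

**Step 8**
Reactants: 12 isopropenyl ketone; 13 ethyl 4-(benzyloxy)acetoacetate
Product: 16 cyclohexenone ester (ring G: C1′=O, quaternary C2′, C3′(CH2OBn)=C4′(CO2Et); epimers at C2′ and C6′), via Michael adduct 14 (not isolated), via aldol 15 (not isolated)
Conditions: Cs2CO3 (10 mol %), THF, 23 °C; then KOtBu (30 mol %), tBuOH, 50 °C
Reagents that add atoms: none
Why: This is a Robinson/Hagemann‑type annulation in which the β‑keto ester adds to C5′. Then C2′, the only enolate position that can form a six‑membered ring, attacks the C3′ ketone. E1cB dehydration towards C4′ makes the closure irreversible, and C2′ forms without control.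

**Step 9**
Reactants: 16 cyclohexenone ester
Product: 19 isotwistene keto ester (C8–C3′ and C12–C6′ bonds formed, C4′=C5′ enoate), via silyl dienol ether 17 (not isolated), via cyclohexadienone 18 (not isolated)
Conditions: Me3SiOTf, Et3N, CH2Cl2, 0 °C; Pd(OAc)2, MeCN, 23 °C; then PhMe, 100 °C, 390 nm LED
Reagents that add atoms: none
Why: Saegusa–Ito dehydrogenation gives the 2,4‑dienone, and only the C2′ epimer with C11 on the diene face can bring the diene under the α face of C8=C12 from the axial C9 chain. The intramolecular Diels–Alder reaction therefore sets C8, C3′ and C6′, and the light recycles the other epimer by Barton–Quinkert dienylketene opening and re‑closure.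

**Step 10**
Reactants: 19 isotwistene keto ester
Product: 21 isotwistanone bis‑lactone (ring F closed, 4′‑epi: C8′ on the side of the C8–C12 bridge), via hydroxy ester 20 (not isolated)
Conditions: H2 (1 atm), Pd/C, EtOAc; then PPTS (cat.), PhMe, 60 °C
Reagents that add atoms: none
Why: Hydrogenation from the less hindered face (the side of the C1′–C2′ bridge), benzyl hydrogenolysis and lactonisation proceed in sequence; the epimerisable C4′ centre is corrected in step 14.

**Step 11**
Reactants: 21 isotwistanone bis‑lactone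
Product: 22 ene‑aldehyde (C6′–CHO, ring C cyclopentene C2′(CH3)=C11H)
Conditions: hν (300 nm), PhH, 23 °C
Reagents that add atoms: none
Why: Norrish α‑cleavage of the non‑enolisable ketone breaks C1′–C2′, the bond that gives the tertiary radical in the five‑membered ring and relieves the most back strain. The acyl radical then takes the neighbouring C11–H by disproportionation, and no ketene path exists because C6′ carries no hydrogen.

**Step 12**
Reactants: 22 ene‑aldehyde
Product: 23 homoallylic alcohol (ring D closed, C11–C1′H(OH), C2′=C9′H2)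
Conditions: Me2AlCl, CH2Cl2, −78 → −20 °C
Reagents that add atoms: none
Why: In the Lewis‑acid carbonyl‑ene reaction the aldehyde, held over the concave face of ring C, bonds to C11 and takes a hydrogen from the C9′ methyl. This sets C11 by cage geometry and gives the only alkene that Bredt's rule allows.

**Step 13**
Reactants: 23 homoallylic alcohol
Product: 24 4′‑epi‑1,2‑dihydro target ketone
Conditions: Dess–Martin periodinane, NaHCO3, CH2Cl2, 23 °C
Reagents that add atoms: none
Why: This is a neutral alcohol oxidation, and the β,γ‑enone cannot move into conjugation because the conjugated isomer would be a bridgehead alkene.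

**Step 14**
Reactants: 24 4′‑epi ketone
Product: 25 1,2‑dihydro target (natural C4′: C8′ on the side of the methylene bridge)
Conditions: KOtBu (20 mol %), tBuOH/THF, 23 °C
Reagents that add atoms: none
Why: Thermodynamic epimerisation through the γ‑lactone enolate is expected to work because, once C2′ is planar, the side of the C2′–C11–C1′ bridge is less crowded than the side facing C7H2; no other centre is enolisable.

**Step 15**
Reactants: 25 1,2‑dihydro target
Product: 27 target CNP0136584.3, via C2 phenylselenide 26 (not isolated)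
Conditions: LiN(iPr)2 (1.05 equiv), THF, −78 °C; PhSeCl; then H2O2, pyridine, CH2Cl2, 0 °C
Reagents that add atoms: none
Why: Kinetic deprotonation occurs at the unhindered C2 methylene rather than at the buried tertiary C4′–H, and selenoxide syn‑elimination can only give C1=C2.

**Compound list**
1 | (1R,5R)-(+)-verbenone | CC1=CC(=O)[C@@H]2C[C@H]1C2(C)C | starting material
2 | 5-(2-iodopropan-2-yl)-4-methyl-2-(trimethylsilyloxy)cyclohexa-1,3-diene | C[Si](C)(C)OC1=CC[C@@H](C(C)(C)I)C(C)=C1 | intermediate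
3 | 5-isopropenyl-4-methyl-2-(trimethylsilyloxy)cyclohexa-1,3-diene | C[Si](C)(C)OC1=CC[C@@H](C(C)=C)C(C)=C1 | intermediate
4 | (S)-4-isopropenyl-3-methylcyclohex-2-enone | O=C1CC[C@@H](C(C)=C)C(C)=C1 | intermediate
5 | 3-ethoxy-3-oxopropylzinc bromide | CCOC(=O)CC[Zn]Br | starting material
6 | ring B silyl enol ether with C10 propanoate chain | CCOC(=O)CC[C@]1(C)C=C(O[Si](C)(C)C)CC[C@H]1C(C)=C | intermediate
7 | ring B alkenyl nonaflate | CCOC(=O)CC[C@]1(C)C=C(OS(=O)(=O)C(F)(F)C(F)(F)C(F)(F)C(F)(F)F)CC[C@H]1C(C)=C | intermediate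
8 | ring A/B ε‑lactone nonaflate | O=C1CC[C@]2(C)C=C(OS(=O)(=O)C(F)(F)C(F)(F)C(F)(F)C(F)(F)F)CC[C@H]2C(C)(C)O1 | intermediate
9 | ring A/B allylsilane | O=C1CC[C@]2(C)C=C(C[Si](C)(C)C)CC[C@H]2C(C)(C)O1 | intermediate
10 | pentan-3-one | CCC(=O)CC | starting material
11 | 2,4-dimethylpenta-1,4-dien-3-one | C=C(C)C(=O)C(C)=C | intermediate
12 | 9β‑H isopropenyl ketone with C8=C12 | O=C1CC[C@]2(C)[C@H](CC(C)C(=O)C(C)=C)C(=C)CC[C@H]2C(C)(C)O1 | intermediate
13 | ethyl 4-(benzyloxy)acetoacetate | CCOC(=O)CC(=O)COCc1ccccc1 | starting material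
14 | Michael adduct | O=C1CC[C@]2(C)[C@H](CC(C)C(=O)C(C)CC(C(=O)OCC)C(=O)COCc3ccccc3)C(=C)CC[C@H]2C(C)(C)O1 | intermediate
15 | ring G aldol | O=C1CC[C@]2(C)[C@H](CC3(C)C(=O)C(C)CC(C(=O)OCC)C3(O)COCc3ccccc3)C(=C)CC[C@H]2C(C)(C)O1 | intermediate
16 | ring G cyclohexenone ester | O=C1CC[C@]2(C)[C@H](CC3(C)C(=O)C(C)CC(C(=O)OCC)=C3COCc3ccccc3)C(=C)CC[C@H]2C(C)(C)O1 | intermediate
17 | ring G silyl dienol ether | O=C1CC[C@]2(C)[C@H](CC3(C)C(O[Si](C)(C)C)=C(C)CC(C(=O)OCC)=C3COCc3ccccc3)C(=C)CC[C@H]2C(C)(C)O1 | intermediate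
18 | ring G 2,4‑cyclohexadienone (both C2′ epimers) | O=C1CC[C@]2(C)[C@H](CC3(C)C(=O)C(C)=CC(C(=O)OCC)=C3COCc3ccccc3)C(=C)CC[C@H]2C(C)(C)O1 | intermediate
19 | isotwistene keto ester | C[C@]12C(=O)[C@]3(C)C=C(C(=O)OCC)[C@@]1(COCc4ccccc4)[C@@]1(CC[C@H]4C(C)(C)OC(=O)CC[C@]4(C)[C@@H]1C2)C3 | intermediate
20 | saturated hydroxy ester | C[C@]12C(=O)[C@]3(C)C[C@@H](C(=O)OCC)[C@@]1(CO)[C@@]1(CC[C@H]4C(C)(C)OC(=O)CC[C@]4(C)[C@@H]1C2)C3 | intermediate
21 | isotwistanone bis‑lactone (4′‑epi) | C[C@]12C(=O)[C@]3(C)C[C@H]4C(=O)OC[C@]14[C@@]1(CC[C@H]4C(C)(C)OC(=O)CC[C@]4(C)[C@@H]1C2)C3 | intermediate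
22 | ene‑aldehyde | CC1=C[C@H]2[C@@]3(C)CCC(=O)OC(C)(C)[C@@H]3CC[C@]24C[C@](C)(C=O)C[C@H]5C(=O)OC[C@@]145 | intermediate
23 | C1′ carbinol with exocyclic methylene (C1′ configuration inconsequential) | C=C1[C@@H]2C(O)[C@]3(C)C[C@H]4C(=O)OC[C@]14[C@@]1(CC[C@H]4C(C)(C)OC(=O)CC[C@]4(C)[C@H]21)C3 | intermediate
24 | 4′‑epi‑1,2‑dihydro target | C=C1[C@@H]2C(=O)[C@]3(C)C[C@H]4C(=O)OC[C@]14[C@@]1(CC[C@H]4C(C)(C)OC(=O)CC[C@]4(C)[C@H]21)C3 | intermediate
25 | 1,2‑dihydro target | C=C1[C@@H]2C(=O)[C@]3(C)C[C@@H]4C(=O)OC[C@]14[C@@]1(CC[C@H]4C(C)(C)OC(=O)CC[C@]4(C)[C@H]21)C3 | intermediate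
26 | C2 phenylselenide | C=C1[C@@H]2C(=O)[C@]3(C)C[C@@H]4C(=O)OC[C@]14[C@@]1(CC[C@H]4C(C)(C)OC(=O)C([Se]c5ccccc5)C[C@]4(C)[C@H]21)C3 | intermediate
27 | CNP0136584.3 | C=C1[C@@H]2C(=O)[C@]3(C)C[C@@H]4C(=O)OC[C@]14[C@@]1(CC[C@H]4C(C)(C)OC(=O)C=C[C@]4(C)[C@H]21)C3 | target

**Total steps:** 15. **Longest linear sequence:** 14 (steps 1–5 and 7–15).

**Steps most likely to fail**

Step 4 (the new ε‑lactonisation). The seven‑membered capture may lose to elimination or simple reduction. The fallback sets out from 7 and returns at 8. Mukaiyama hydration (Co(acac)2, PhSiH3, O2) gives the tertiary alcohol ester F1. LiOH then gives the hydroxy acid F2. Yamaguchi activation (2,4,6‑trichlorobenzoyl chloride, Et3N, then DMAP at high dilution) closes ring A through the acyl C–O bond instead.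

Step 8 (quaternary C2′ by aldol). The hindered enolate may not close, or the C7′ methylene may attack C1′ instead. The fallback sets out from 12 and returns at 18. tBuMe2SiOTf/Et3N gives the 2‑silyloxydiene F3. A thermal Diels–Alder reaction with ethyl 4‑(benzyloxy)but‑2‑ynoate (PhMe, 140 °C) gives the cyclohexa‑1,4‑diene silyl enol ether F4. Pd(OAc)2 then delivers dienone 18, so ring G is made by cycloaddition instead of condensation.

Step 11 (photochemical α‑cleavage). Cleavage on the C6′ side, decarbonylation or hydrogen transfer from the methyl group may compete. The fallback sets out from 21 and returns at 22. LiAlH(OtBu)3 gives the C1′ alcohol F5. PhI(OAc)2/I2 under visible light (alkoxy‑radical β‑scission) gives the tertiary iodo aldehyde F6. DBU then eliminates to the more stable endocyclic cyclopentene 22.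

**Further compounds**
F1 | step 4 | tertiary alcohol ester | CCOC(=O)CC[C@]1(C)C=C(OS(=O)(=O)C(F)(F)C(F)(F)C(F)(F)C(F)(F)F)CC[C@H]1C(C)(C)O
F2 | step 4 | hydroxy acid | OC(=O)CC[C@]1(C)C=C(OS(=O)(=O)C(F)(F)C(F)(F)C(F)(F)C(F)(F)F)CC[C@H]1C(C)(C)O
F3 | step 8 | 2‑silyloxydiene | O=C1CC[C@]2(C)[C@H](CC(C)=C(O[Si](C)(C)C(C)(C)C)C(C)=C)C(=C)CC[C@H]2C(C)(C)O1
F4 | step 8 | cyclohexa‑1,4‑diene silyl enol ether | O=C1CC[C@]2(C)[C@H](CC3(C)C(O[Si](C)(C)C(C)(C)C)=C(C)CC(C(=O)OCC)=C3COCc3ccccc3)C(=C)CC[C@H]2C(C)(C)O1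
F5 | step 11 | C1′ alcohol | C[C@]12C(O)[C@]3(C)C[C@H]4C(=O)OC[C@]14[C@@]1(CC[C@H]4C(C)(C)OC(=O)CC[C@]4(C)[C@@H]1C2)C3
F6 | step 11 | tertiary iodo aldehyde | CC1(I)C[C@H]2[C@@]3(C)CCC(=O)OC(C)(C)[C@@H]3CC[C@]24C[C@](C)(C=O)C[C@H]5C(=O)OC[C@@]145
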